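The numbers are made up; the run is a simulation.

A small charge of protic impurity, 4.05 mM, is where the quick number you asked for has to begin, because every end it caps stays a chain end.

common to all: first end groups 0.081 M; protic impurity 4.05 mM; time 5.0 d

| run | second end groups |
|---|---|
| eta | 0.0891 M |
| beta | 0.120 M |

    first end groups + protic impurity → quenched substrate (k1 = 3.79 /M/h)
    released group → by-product carried off (k2 = 0.0456 /h)
    first end groups + second end groups ⇌ links + released group (K3 = 0.91, k3 = 122 /M/h)

- which of the two ends with the longer chains by the average number of monomer units in a chain (unreacted monomers counted as chains of one) ("neither" if they lie within 10%) (eta / beta / neither)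
- average number of monomer units in a chain (unreacted monomers counted as chains of one) at the end, eta
- average number of monomer units in a chain (unreacted monomers counted as chains of one) at the end, beta

- each molecule carries two end groups: a chain counts once for every two ends that are left, dead ends included; the units are half of the end groups of the two monomers charged
- run time (eta): 5.0 d

The impurity's half-life against the charged first end groups is 2.26 h, far shorter than the run of 5.0 d, so it is counted as spent at once, leaving 0.0770 M of usable first ends. Linking has a half-life near 0.0638 h, against 0.63 d for the released group's removal, so linking sits at equilibrium and removal is the rate-limiting step.

Write A, B, L and W for first ends, second ends, links and released group, K for the equilibrium constant and k for the removal constant. Then W = KAB/L, and differentiating gives dL/dt = kKAB/D, where D = L + K(A+B) + W. With D held at a mean, this is a second-order law in which ln(B/A) rises in a straight line, at slope gκ, where g is the excess of B over A and κ = kK/D.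

For eta, g is 0.0121 M. The opening burst gives L = 0.0404 M, ln(B/A) = 0.287 and D = 0.158 M. Supposing A used up at the end gives D = 0.0880 M, a mean of 0.123 M, and so A = 0.0103 M.

Putting that A back in gives 0.0666 M of links, 0.003165 M of released group and a mean D of 0.129 M. The result is 0.322 /M/h, the pace constant of removal-limited linking, and A = 0.0108 M. Charged ends over ends left, capped ones included, then give 4.51 for eta.

Beta borrows κ, a shortcut, with g = 0.0430 M. Its burst gives 0.0469 M of links, then A = 0.003642 M, and so 3.70. The longer chains are expected in eta.

The forecast says eta, with 4.7 and 3.6: “Both runs reach similar link counts, but beta's large excess of second end groups leaves many more unreacted ends”.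

The simulation gives eta, at 4.81 against 3.63 for beta.

In eta the quench had 99.7% of its turnover behind it by 2.50 d. Linking went on as released group left: at 2.50 d, 78.3% of the first ends had reacted, with 0.00797 M of released group standing and 0.0514 M carried off. Run for 3.0 d instead, κ gives 3.55 units per chain; eta read at that time holds 3.62, with links at 76.0%.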